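## Retrosynthetic overview

1. The last bond made is C2–O: the diosphenol comes from α'-oxidation of α-methylene ketone 20.
2. C19 and C18 enter together by conjugate methylation of Δ4-3-ketone 16 (sets the cis ring fusion) with Mannich trapping of the enolate.
3. The key C–O bond is C7–O, made by a new copper-catalysed 1,6-boration/oxidation of linear dienone 13 (sets C7), then acetylation.
4. Ring A is formed second, by Mukaiyama–Michael/aldol annulation on silyl enol ether 9; the C9 quaternary centre comes from conjugate addition of zinc reagent 8 (carries C13) to enone 4.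
5. Ring B is formed first, from 3,4-dimethylanisole 1 by Birch reduction and enantioselective isomerisation (sets C8).

Assumption: 1 and the (R)-half-ester 5 are taken as commercial; clerodane numbering is used (C18 = C4 methylene, C19 = C5 methyl, C20 = C9 methyl, C17 = C8 methyl, C15 = ester carbon) and β means the face of H-10 in the target.

## Route

Step 1
Reactants: 1 3,4-dimethylanisole
Product: 3 3,4-dimethylcyclohex-3-en-1-one, via Birch diene 2 (not isolated)
Conditions: Li, NH3 (l), t-BuOH, THF, −78 to −33 °C; then oxalic acid, MeOH/H2O, 20 °C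
Reagents that add atoms: water, O
Why: Birch reduction leaves the methoxy group and both methyls on the two unreduced double bonds, and mild enol-ether hydrolysis gives the unconjugated β,γ-enone without moving the tetrasubstituted alkene.

Step 2
Reactants: 3 3,4-dimethylcyclohex-3-en-1-one
Product: 4 (R)-3,4-dimethylcyclohex-2-en-1-one
Conditions: cinchona-derived chiral primary–tertiary diamine (10 mol %, pseudo-enantiomer giving R), CF3CO2H (20 mol %), toluene, −25 °C
Reagents that add atoms: none
Why: Amine-catalysed enantioselective olefin isomerisation (dienamine formation, then catalyst-directed γ-protonation at C8), a proton-transfer catalysis established for Birch-derived cyclohex-3-enones, moves the alkene into conjugation and sets C8 under catalyst control.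

Step 3
Reactants: 5 (R)-5-methoxy-3-methyl-5-oxopentanoic acid
Product: 6 methyl (R)-5-hydroxy-3-methylpentanoate
Conditions: BH3·SMe2, THF, 0 to 20 °C; MeOH quench
Reagents that add atoms: none
Why: Chemoselective borane reduction of a carboxylic acid beside a methyl ester; the C13 stereocentre is not touched.

Step 4
Reactants: 6 methyl (R)-5-hydroxy-3-methylpentanoate
Product: 7 methyl (S)-5-iodo-3-methylpentanoate
Conditions: PPh3, I2, imidazole, CH2Cl2, 0 °C (crude 6 used at once)
Reagents that add atoms: iodine, II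
Why: Appel-type iodination of the primary alcohol, run directly on crude 6 to outpace δ-lactonisation; the descriptor changes only through priorities.

Step 5
Reactants: 7 methyl (S)-5-iodo-3-methylpentanoate; 4 (R)-3,4-dimethylcyclohex-2-en-1-one
Product: 9 methyl (3R)-3-methyl-5-[(1S,6R)-1,6-dimethyl-3-(trimethylsilyloxy)cyclohex-2-en-1-yl]pentanoate, via organozinc iodide 8 (not isolated)
Conditions: Zn dust, LiCl, THF, 40 °C; then 4, CuBr·SMe2 (10 mol %), TMSCl, HMPA, THF, −40 to 0 °C
Reagents that add atoms: zinc, [Zn] (in 8 only); chlorotrimethylsilane, C[Si](C)(C)Cl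
Why: Zinc insertion followed by copper-catalysed, TMSCl/HMPA-accelerated conjugate addition (Nakamura–Kuwajima conditions, ester-tolerant) forms the C9 quaternary centre by axial attack anti to the pseudoaxial C8 methyl of 4 (C20 cis to C17) and traps the enolate regiospecifically as the C5=C10 silyl enol ether.

Step 6
Reactants: 9 silyl enol ether from step 5; 10 methyl vinyl ketone
Product: 12 methyl (13R)-3-oxo-18,19-dinorclerod-4-en-15-oate (8α-methyl; 9α-methyl; 9β-side chain; 10β-H), via diketone 11 (not isolated)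
Conditions: TiCl4, CH2Cl2, −78 °C; then NaOMe, MeOH, 50 °C
Reagents that add atoms: none
Why: Mukaiyama–Michael addition to TiCl4-activated methyl vinyl ketone and NaOMe-mediated aldol condensation (Robinson annulation) close ring A, and C10 is set thermodynamically because base equilibrates the C10–H of diketone 11 to the epimer with the C10 arm equatorial and cis-1,3 to the equatorial C8 methyl (10β-H).

Step 7
Reactants: 12 methyl (13R)-3-oxo-18,19-dinorclerod-4-en-15-oate
Product: 13 methyl (13R)-3-oxo-18,19-dinorcleroda-4,6-dien-15-oate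
Conditions: chloranil, t-BuOH, reflux
Reagents that add atoms: none
Why: Chloranil dehydrogenation of a Δ4-3-ketone through its 3,5-dienol (hydride loss from C7) gives the linear 4,6-dien-3-one, the standard 19-nor-steroid protocol, without touching a stereocentre.

Step 8
Reactants: 13 methyl (13R)-3-oxo-18,19-dinorcleroda-4,6-dien-15-oate
Product: 15 methyl (13R)-7β-hydroxy-3-oxo-18,19-dinorclerod-4-en-15-oate, via C7 boronate 14 (not isolated)
Conditions: CuCl (5 mol %), IPr·HCl (5 mol %), NaOtBu (10 mol %), B2pin2, MeOH, THF, 0 to 20 °C; then NaBO3·4H2O, THF/H2O, 20 °C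
Reagents that add atoms: bis(pinacolato)diboron, CC1(C)OB(OC1(C)C)B1OC(C)(C)C(C)(C)O1 (Bpin of 14 only); sodium perborate tetrahydrate, O[B-]1(O)OO[B-](O)(O)OO1.[Na+].[Na+] (the C7 oxygen)
Why: Proposed new method: the (NHC)Cu–Bpin species should add to the unhindered δ-carbon C7 of the linear dienone (1,4-addition is shut down because C5 is fully substituted) from the β face, opposite the axial C9 methyl that is 1,3-syn-axial to any α approach, after which MeOH protonates the copper dienolate and NaBO3 oxidises the C–B bond with retention to the equatorial 7β-alcohol trans to the C8 methyl; the closest known reactions are copper-catalysed β-boration of enones and 1,6-boration of acyclic dienoates with oxidative work-up, not yet shown on ring-fused 4,6-dien-3-ones.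

Step 9
Reactants: 15 methyl (13R)-7β-hydroxy-3-oxo-18,19-dinorclerod-4-en-15-oate
Product: 16 methyl (13R)-7β-acetoxy-3-oxo-18,19-dinorclerod-4-en-15-oate
Conditions: Ac2O, pyridine, DMAP (cat.), CH2Cl2, 0 to 20 °C
Reagents that add atoms: acetic anhydride, CC(=O)OC(C)=O
Why: DMAP-catalysed acetylation of the secondary alcohol; the δ-acetoxy enone tolerates pyridine at this temperature and the configuration at C7 is retained.

Step 10
Reactants: 16 methyl (13R)-7β-acetoxy-3-oxo-18,19-dinorclerod-4-en-15-oate
Product: 20 methyl (13R)-7β-acetoxy-3-oxo-5β-methyl-10β-H-clerod-4(18)-en-15-oate, via silyl enol ether 17 (not isolated), via Mannich base 18 (not isolated), via methiodide 19 (not isolated)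
Conditions: Me2CuLi, TMSCl, THF, −78 to −40 °C; then [CH2=NMe2]I, CH2Cl2, 20 °C; then MeI, MeOH; then NaHCO3, H2O/CH2Cl2
Reagents that add atoms: lithium dimethylcuprate, [Li+].C[Cu-]C (C19); N,N-dimethylmethyleneiminium iodide, C=[N+](C)C.[I-] (C18); chlorotrimethylsilane, C[Si](C)(C)Cl (in 17 only); iodomethane, CI (in 19 only)
Why: TMSCl-accelerated cuprate conjugate addition delivers C19 to C5 from the β face, cis to H10 as for Δ1(9)-octal-2-ones and anti to the axial C9 methyl, which sets the cis-decalin, and the regiospecific silyl enol ether is intercepted at C4 by the iminium salt (Mannich reaction) before quaternisation and E1cB elimination give the exocyclic enone.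

Step 11
Reactants: 20 methyl (13R)-7β-acetoxy-3-oxo-5β-methyl-10β-H-clerod-4(18)-en-15-oate
Product: 22 methyl (5S,7S,8S,9R,10R,13R)-7-acetoxy-2-hydroxy-3-oxocleroda-1,4(18)-dien-15-oate, via 2,3-diketone 21 (not isolated)
Conditions: SeO2, 1,4-dioxane/H2O, 90 °C
Reagents that add atoms: selenium dioxide, O=[Se]=O
Why: Riley oxidation attacks the only enolisable position (C2; C4 has no hydrogen and the exocyclic alkene has no allylic C–H) to give the 2,3-diketone, which enolises towards C1 to the hydrogen-bonded diosphenol, making the C2–O bond without touching a stereocentre.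

## Compound list

1 | 3,4-dimethylanisole | COc1ccc(C)c(C)c1 | starting material
2 | 1-methoxy-4,5-dimethylcyclohexa-1,4-diene | COC1=CCC(C)=C(C)C1 | intermediate
3 | 3,4-dimethylcyclohex-3-en-1-one | O=C1CCC(C)=C(C)C1 | intermediate
4 | (R)-3,4-dimethylcyclohex-2-en-1-one | O=C1C=C(C)[C@H](C)CC1 | intermediate
5 | (R)-5-methoxy-3-methyl-5-oxopentanoic acid (methyl hydrogen (R)-3-methylglutarate) | OC(=O)C[C@@H](C)CC(=O)OC | starting material
6 | methyl (R)-5-hydroxy-3-methylpentanoate | OCC[C@@H](C)CC(=O)OC | intermediate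
7 | methyl (S)-5-iodo-3-methylpentanoate | ICC[C@@H](C)CC(=O)OC | intermediate
8 | [(3S)-5-methoxy-3-methyl-5-oxopentyl]zinc iodide | I[Zn]CC[C@@H](C)CC(=O)OC | intermediate
9 | methyl (3R)-3-methyl-5-[(1S,6R)-1,6-dimethyl-3-(trimethylsilyloxy)cyclohex-2-en-1-yl]pentanoate (side chain trans to the ring CH-methyl) | C[Si](C)(C)OC1=C[C@@](C)(CC[C@@H](C)CC(=O)OC)[C@H](C)CC1 | intermediate
10 | methyl vinyl ketone (but-3-en-2-one) | C=CC(C)=O | starting material
11 | methyl (3R)-5-[(1S,2R,6R)-1,6-dimethyl-3-oxo-2-(3-oxobutyl)cyclohexyl]-3-methylpentanoate | CC(=O)CC[C@@H]1[C@@](C)(CC[C@@H](C)CC(=O)OC)[C@H](C)CCC1=O | intermediate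
12 | methyl (13R)-3-oxo-18,19-dinorclerod-4-en-15-oate (8α-Me, 9α-Me, 9β-side chain, 10β-H) | O=C1CC[C@@H]2[C@@](C)(CC[C@@H](C)CC(=O)OC)[C@H](C)CCC2=C1 | intermediate
13 | methyl (13R)-3-oxo-18,19-dinorcleroda-4,6-dien-15-oate (same ring-B centres as 12) | O=C1CC[C@@H]2[C@@](C)(CC[C@@H](C)CC(=O)OC)[C@H](C)C=CC2=C1 | intermediate
14 | 7β-(pinacolatoboryl) derivative of 12 | O=C1CC[C@@H]2[C@@](C)(CC[C@@H](C)CC(=O)OC)[C@H](C)[C@@H](B3OC(C)(C)C(C)(C)O3)CC2=C1 | intermediate
15 | methyl (13R)-7β-hydroxy-3-oxo-18,19-dinorclerod-4-en-15-oate (OH trans to the C8 methyl) | O=C1CC[C@@H]2[C@@](C)(CC[C@@H](C)CC(=O)OC)[C@H](C)[C@@H](O)CC2=C1 | intermediate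
16 | methyl (13R)-7β-acetoxy-3-oxo-18,19-dinorclerod-4-en-15-oate | O=C1CC[C@@H]2[C@@](C)(CC[C@@H](C)CC(=O)OC)[C@H](C)[C@@H](OC(C)=O)CC2=C1 | intermediate
17 | methyl 7β-acetoxy-3-(trimethylsilyloxy)-18-nor-5β-methyl-10β-H-clerod-3-en-15-oate (cis-decalin) | C1=C(O[Si](C)(C)C)CC[C@@H]2[C@@](C)(CC[C@@H](C)CC(=O)OC)[C@H](C)[C@@H](OC(C)=O)C[C@]12C | intermediate
18 | methyl 7β-acetoxy-18-(dimethylamino)-3-oxo-5β-methyl-10β-H-clerodan-15-oate (C4 epimers) | CN(C)CC1C(=O)CC[C@@H]2[C@@](C)(CC[C@@H](C)CC(=O)OC)[C@H](C)[C@@H](OC(C)=O)C[C@]12C | intermediate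
19 | trimethylammonium iodide of 18 | C[N+](C)(C)CC1C(=O)CC[C@@H]2[C@@](C)(CC[C@@H](C)CC(=O)OC)[C@H](C)[C@@H](OC(C)=O)C[C@]12C.[I-] | intermediate
20 | methyl (13R)-7β-acetoxy-3-oxo-5β-methyl-10β-H-clerod-4(18)-en-15-oate | C=C1C(=O)CC[C@@H]2[C@@](C)(CC[C@@H](C)CC(=O)OC)[C@H](C)[C@@H](OC(C)=O)C[C@]12C | intermediate
21 | methyl (13R)-7β-acetoxy-2,3-dioxo-5β-methyl-10β-H-clerod-4(18)-en-15-oate | C=C1C(=O)C(=O)C[C@@H]2[C@@](C)(CC[C@@H](C)CC(=O)OC)[C@H](C)[C@@H](OC(C)=O)C[C@]12C | intermediate
22 | methyl (5S,7S,8S,9R,10R,13R)-7-acetoxy-2-hydroxy-3-oxocleroda-1,4(18)-dien-15-oate (CNP0180040.1) | C=C1C(=O)C(O)=C[C@@H]2[C@@](C)(CC[C@@H](C)CC(=O)OC)[C@H](C)[C@@H](OC(C)=O)C[C@]12C | target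

## Step count and risks

Total steps: 11. Longest linear sequence: 9 steps (1 → 22 through steps 1, 2, 5–11; the branch from 5 through steps 3, 4, 5–11 is also 9).

The three steps most likely to fail:

**Step 8 (the proposed new 1,6-boration/oxidation).** Risks are 1,4- versus 1,6-selectivity, attack on the α face, or plain reduction of the dienone. The fallback uses known chemistry and sets out from dienone 13. mCPBA (NaHCO3, CH2Cl2) epoxidises the electron-richer γ,δ-alkene from the open β face to give the 6β,7β-epoxide F2. SmI2 (THF/MeOH, −78 °C) then cleaves the C6–O bond, which is vinylogously α to the ketone, and leaves the C7–O bond intact, giving the β,γ-unsaturated 7β-hydroxy ketone F3. Brief treatment of F3 with DBU moves the alkene into conjugation and the route is rejoined at alcohol 15.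

**Step 5 (zinc–copper conjugate addition making the C9 quaternary centre next to the C8 methyl).** The risk is low conversion with the hindered β,β-disubstituted enone. The fallback sets out from enone 4 and iodide 7 and drops the preformed organometallic. A nickel-catalysed reductive conjugate addition (NiCl2(dme), neocuproine, Mn powder, Et3SiCl, DMF) couples the alkyl iodide through a silyloxy-allyl nickel intermediate, with the same anti approach to the C8 methyl, and gives the triethylsilyl enol ether F1. F1 is taken through the Mukaiyama–Michael/aldol sequence of step 6 unchanged and the route is rejoined at enone 12.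

**Step 11 (SeO2 oxidation beside a reactive α-methylene ketone).** Risks are competing 1,2-dehydrogenation and addition to the exocyclic enone. The fallback sets out from ketone 20 and replaces the one-step oxidation by a Rubottom sequence. TMSOTf/Et3N gives the 2-silyloxy diene F4. Dimethyldioxirane oxidises the enol-ether double bond and silyl migration gives the 2-silyloxy ketone F5. Citric acid in MeOH frees the 2-hydroxy ketone F6. Dess–Martin periodinane then oxidises F6 to diketone 21, which enolises to target 22.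

## Further compounds

F1 | step 5 | methyl (3R)-3-methyl-5-[(1S,6R)-1,6-dimethyl-3-(triethylsilyloxy)cyclohex-2-en-1-yl]pentanoate | CC[Si](CC)(CC)OC1=C[C@@](C)(CC[C@@H](C)CC(=O)OC)[C@H](C)CC1
F2 | step 8 | methyl (13R)-6β,7β-epoxy-3-oxo-18,19-dinorclerod-4-en-15-oate | O=C1CC[C@@H]2[C@@](C)(CC[C@@H](C)CC(=O)OC)[C@H](C)[C@H]3O[C@H]3C2=C1
F3 | step 8 | methyl (13R)-7β-hydroxy-3-oxo-18,19-dinorclerod-5-en-15-oate | O=C1CC[C@@H]2[C@@](C)(CC[C@@H](C)CC(=O)OC)[C@H](C)[C@@H](O)C=C2C1
F4 | step 11 | methyl 7β-acetoxy-3-(trimethylsilyloxy)-5β-methyl-10β-H-cleroda-2,4(18)-dien-15-oate | C=C1C(O[Si](C)(C)C)=CC[C@@H]2[C@@](C)(CC[C@@H](C)CC(=O)OC)[C@H](C)[C@@H](OC(C)=O)C[C@]12C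
F5 | step 11 | methyl 7β-acetoxy-3-oxo-2-(trimethylsilyloxy)-5β-methyl-10β-H-clerod-4(18)-en-15-oate (C2 epimers) | C=C1C(=O)C(O[Si](C)(C)C)C[C@@H]2[C@@](C)(CC[C@@H](C)CC(=O)OC)[C@H](C)[C@@H](OC(C)=O)C[C@]12C
F6 | step 11 | methyl 7β-acetoxy-2-hydroxy-3-oxo-5β-methyl-10β-H-clerod-4(18)-en-15-oate (C2 epimers) | C=C1C(=O)C(O)C[C@@H]2[C@@](C)(CC[C@@H](C)CC(=O)OC)[C@H](C)[C@@H](OC(C)=O)C[C@]12C
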